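**Retrosynthetic overview**
- The target is (2S)-5,4'-dihydroxy-6,7-dimethoxy-8-prenylflavanone; O4' is carried as an acetate and O5 as a methyl ether, both released at the end (chelation-controlled O5 demethylation, then neutral deacetylation).
- Key disconnection C4–C4a: ring C, the only ring formed, is closed by intramolecular Friedel-Crafts acylation of a chiral 3-aryl-3-aryloxypropanoic acid. The strategy rests on C4a being the single hydrogen-bearing carbon of ring A once O1, O5, O6, O7 and the C8 prenyl group are in place, and on its activation by O1 and O5 (ortho) and O7 (para).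
- Disconnection C2–O1: Mitsunobu etherification with inversion between 2-prenyl-3,4,5-trimethoxyphenol and an allyl (R)-3-aryl-3-hydroxypropanoate, then palladium-catalysed deallylation.
- The (R)-hydroxy ester comes from 4'-hydroxyacetophenone by carboxylation with diallyl carbonate, O-acetylation and asymmetric transfer hydrogenation; the phenol comes from 3,4,5-trimethoxyphenol by ortho C-prenylation.
- Ring order: rings A and B are purchased; ring C is formed in step 7.

Key step: step 7

Assumption: the descriptor at C2 in the SMILES reads as (2S) (O1 > C1' > C3 > H), so the (2S) flavanone is the compound made.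

**Route**

Step 1
Reactants: 1 3,4,5-trimethoxyphenol; 2 prenyl bromide (1-bromo-3-methylbut-2-ene)
Product: 3 3,4,5-trimethoxy-2-(3-methylbut-2-en-1-yl)phenol
Conditions: NaH (1.05 equiv), toluene, 0 °C to rt
Reagents that add atoms: none
Why: Ortho C-alkylation of a phenoxide: in a non-polar solvent the sodium phenoxide reacts as a tight ion pair through its ortho carbon in an SN2 reaction at the primary allylic carbon, and since both ortho positions of 1 are equivalent and the para position is blocked, one C-prenyl regioisomer should form.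

Step 2
Reactants: 4 4'-hydroxyacetophenone; 5 diallyl carbonate
Product: 6 allyl 3-(4-hydroxyphenyl)-3-oxopropanoate
Conditions: NaH (3.5 equiv), THF, reflux; then 1 M HCl, 0 °C
Reagents that add atoms: none
Why: Crossed Claisen condensation of the ketone enolate with the carbonate, driven by deprotonation of the β-keto ester product, with the phenol held as its phenoxide and any aryl carbonate formed at oxygen returned to phenoxide by the allyloxide released.

Step 3
Reactants: 6 allyl 3-(4-hydroxyphenyl)-3-oxopropanoate
Product: 7 allyl 3-(4-acetoxyphenyl)-3-oxopropanoate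
Conditions: Ac2O (1.05 equiv), pyridine, CH2Cl2, 0 °C
Reagents that add atoms: acetic anhydride, CC(=O)OC(C)=O
Why: Pyridine-mediated O-acylation, in which the phenol should react much faster than the enol of the β-keto ester when one equivalent of anhydride is used in the cold.

Step 4
Reactants: 7 allyl 3-(4-acetoxyphenyl)-3-oxopropanoate
Product: 8 allyl (3R)-3-(4-acetoxyphenyl)-3-hydroxypropanoate
Conditions: RuCl[(R,R)-TsDPEN](p-cymene) (1 mol %), HCO2H/Et3N (5:2), EtOAc, 30 °C
Reagents that add atoms: none
Why: Noyori-Ikariya asymmetric transfer hydrogenation, in which the ruthenium hydride and the ligand N–H deliver hydrogen to one carbonyl face fixed by the aryl/p-cymene CH–π contact, so that the (R,R) ligand should give the (R) alcohol as it does for aryl alkyl ketones, leaving the allyl ester and aryl acetate untouched.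

Step 5
Reactants: 3 3,4,5-trimethoxy-2-(3-methylbut-2-en-1-yl)phenol; 8 allyl (3R)-3-(4-acetoxyphenyl)-3-hydroxypropanoate
Product: 9 allyl (3S)-3-(4-acetoxyphenyl)-3-[3,4,5-trimethoxy-2-(3-methylbut-2-en-1-yl)phenoxy]propanoate
Conditions: PPh3 (1.5 equiv), DIAD (1.5 equiv, slow addition), toluene, 0 °C to rt
Reagents that add atoms: none
Why: Mitsunobu reaction, in which the alcohol is activated as its alkoxyphosphonium ion and displaced by the phenoxide in an SN2 step with inversion, turning the (R) carbinol carbon into the (S) aryl ether, while the para acetate disfavours benzylic ionisation and the neutral medium spares both esters.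

Step 6
Reactants: 9 allyl (3S)-3-(4-acetoxyphenyl)-3-[3,4,5-trimethoxy-2-(3-methylbut-2-en-1-yl)phenoxy]propanoate
Product: 10 (3S)-3-(4-acetoxyphenyl)-3-[3,4,5-trimethoxy-2-(3-methylbut-2-en-1-yl)phenoxy]propanoic acid
Conditions: Pd(PPh3)4 (3 mol %), HCO2H, Et3N, THF, rt
Reagents that add atoms: none
Why: Tsuji-Trost deallylation, in which zerovalent palladium ionises the allyl ester to a π-allyl complex that formate reduces to propene, under near-neutral conditions that avoid both β-elimination of the aryloxide and aminolysis of the aryl acetate.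

Step 7
Reactants: 10 (3S)-3-(4-acetoxyphenyl)-3-[3,4,5-trimethoxy-2-(3-methylbut-2-en-1-yl)phenoxy]propanoic acid
Product: 12 (2S)-4'-O-acetyl-5,6,7-trimethoxy-8-prenylflavanone, via acid chloride 11 (not isolated)
Conditions: 1-chloro-N,N,2-trimethylprop-1-en-1-amine (1.05 equiv), CH2Cl2, 0 °C to rt; then (CF3)2CHOH, 2,6-di-tert-butylpyridine (1.2 equiv), 0 °C to rt
Reagents that add atoms: none
Why: The α-chloroenamine turns the acid into acyl chloride 11 without releasing HCl, and in the fluoroalcohol hydrogen bonding to the carbonyl oxygen and the departing chloride polarises C4 towards an acylium ion, which C4a attacks in an electrophilic aromatic substitution before loss of the C4a proton restores ring A. The closest known reaction type is the intramolecular Friedel-Crafts acylation of 3-aryloxypropanoyl chlorides to chroman-4-ones, including its catalyst-free variant in fluoroalcohol solvent. Ring C closes in a 6-exo-trig mode, C4a adding to the acyl carbon whose C=O bond lies outside the new ring. No stereocentre is created, and C2 keeps its configuration because the C2–O1 bond is never broken and the 4'-acetate destabilises a benzylic cation at C2. Regioselectivity needs no control, since C4a is the only ring carbon bearing hydrogen and is activated ortho by O1 and O5 and para by O7. The selectivity needed is arene over prenyl alkene, which the high nucleophilicity of C4a should secure by allowing reaction at or below room temperature while the hindered pyridine takes up the HCl that could otherwise add to the alkene.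

Step 8
Reactants: 12 (2S)-4'-O-acetyl-5,6,7-trimethoxy-8-prenylflavanone
Product: 14 (2S)-4'-O-acetyl-5-hydroxy-6,7-dimethoxy-8-prenylflavanone, via O5-dichloroboryl chelate 13 (not isolated)
Conditions: BCl3 (1.0 M in CH2Cl2, 1.3 equiv), CH2Cl2, −78 to −20 °C; then H2O, 0 °C
Reagents that add atoms: none
Why: Chelation-controlled demethylation of a peri-methoxy ketone, in which BCl3 bridges the C4 carbonyl and O5 in a six-membered chelate so that chloride cleaves only that O–CH3 bond, leaving the 6- and 7-methoxy groups, the aryl acetate and the prenyl group intact at low temperature.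

Step 9
Reactants: 14 (2S)-4'-O-acetyl-5-hydroxy-6,7-dimethoxy-8-prenylflavanone
Product: 15 (2S)-5,4'-dihydroxy-6,7-dimethoxy-8-prenylflavanone (target)
Conditions: NH4OAc (10 equiv), MeOH/H2O (4:1), rt
Reagents that add atoms: none
Why: Ammonium acetate-mediated neutral solvolysis of an aryl acetate, the most electrophilic acyl group present, at a pH that should avoid both the base-induced ring opening to the chalcone that would racemise C2 and acid-promoted addition to the prenyl alkene.

**Compound list**
1 | 3,4,5-trimethoxyphenol | COc1cc(O)cc(OC)c1OC | starting material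
2 | prenyl bromide (1-bromo-3-methylbut-2-ene) | CC(C)=CCBr | starting material
3 | 3,4,5-trimethoxy-2-(3-methylbut-2-en-1-yl)phenol | COc1c(OC)cc(O)c(CC=C(C)C)c1OC | intermediate
4 | 4'-hydroxyacetophenone | CC(=O)c1ccc(O)cc1 | starting material
5 | diallyl carbonate | C=CCOC(=O)OCC=C | starting material
6 | allyl 3-(4-hydroxyphenyl)-3-oxopropanoate | O=C(CC(=O)OCC=C)c1ccc(O)cc1 | intermediate
7 | allyl 3-(4-acetoxyphenyl)-3-oxopropanoate | CC(=O)Oc1ccc(cc1)C(=O)CC(=O)OCC=C | intermediate
8 | allyl (3R)-3-(4-acetoxyphenyl)-3-hydroxypropanoate | O[C@@H](c1ccc(OC(C)=O)cc1)CC(=O)OCC=C | intermediate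
9 | allyl (3S)-3-(4-acetoxyphenyl)-3-[3,4,5-trimethoxy-2-(3-methylbut-2-en-1-yl)phenoxy]propanoate | COc1c(OC)cc(c(CC=C(C)C)c1OC)O[C@H](c1ccc(OC(C)=O)cc1)CC(=O)OCC=C | intermediate
10 | (3S)-3-(4-acetoxyphenyl)-3-[3,4,5-trimethoxy-2-(3-methylbut-2-en-1-yl)phenoxy]propanoic acid | COc1c(OC)cc(c(CC=C(C)C)c1OC)O[C@H](c1ccc(OC(C)=O)cc1)CC(=O)O | intermediate
11 | (3S)-3-(4-acetoxyphenyl)-3-[3,4,5-trimethoxy-2-(3-methylbut-2-en-1-yl)phenoxy]propanoyl chloride | COc1c(OC)cc(c(CC=C(C)C)c1OC)O[C@H](c1ccc(OC(C)=O)cc1)CC(=O)Cl | intermediate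
12 | (2S)-4'-O-acetyl-5,6,7-trimethoxy-8-prenylflavanone | COc1c(OC)c2c(c(CC=C(C)C)c1OC)O[C@H](c1ccc(OC(C)=O)cc1)CC2=O | intermediate
13 | (2S)-4'-O-acetyl-5-O-dichloroboryl-6,7-dimethoxy-8-prenylflavanone | COc1c(OB(Cl)Cl)c2c(c(CC=C(C)C)c1OC)O[C@H](c1ccc(OC(C)=O)cc1)CC2=O | intermediate
14 | (2S)-4'-O-acetyl-5-hydroxy-6,7-dimethoxy-8-prenylflavanone | COc1c(O)c2c(c(CC=C(C)C)c1OC)O[C@H](c1ccc(OC(C)=O)cc1)CC2=O | intermediate
15 | (2S)-5,4'-dihydroxy-6,7-dimethoxy-8-prenylflavanone | COc1c(O)c2c(c(CC=C(C)C)c1OC)O[C@H](c1ccc(O)cc1)CC2=O | target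

**Totals**
Total step count: 9. Longest linear sequence: 8 steps (from 4 through steps 2 to 9).

**Steps most likely to fail**

Step 7. The HCl set free on ring closure may add to the trisubstituted prenyl alkene or start cation-olefin chemistry, and the acidic, ionising medium may loosen the benzylic C2–O1 bond and erode the configuration. The fallback carries a monosubstituted allyl group, far less easily protonated, through the acylation and grows it into the prenyl group afterwards. It sets out from 1 and returns at 12.
- O-allylation of 1 (allyl bromide, K2CO3, acetone) should give allyl 3,4,5-trimethoxyphenyl ether F1.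
- Aromatic Claisen rearrangement (N,N-diethylaniline, 190 °C) should give 2-allyl-3,4,5-trimethoxyphenol F2.
- Mitsunobu coupling with 8 under the conditions of step 5 should give allyl (3S)-3-(4-acetoxyphenyl)-3-(2-allyl-3,4,5-trimethoxyphenoxy)propanoate F3.
- Deallylation of the ester as in step 6 should give (3S)-3-(4-acetoxyphenyl)-3-(2-allyl-3,4,5-trimethoxyphenoxy)propanoic acid F4.
- The α-chloroenamine should give (3S)-3-(4-acetoxyphenyl)-3-(2-allyl-3,4,5-trimethoxyphenoxy)propanoyl chloride F5, which is cyclised in the fluoroalcohol or, now without risk to the side chain, with SnCl4 in CH2Cl2 at −78 °C to (2S)-4'-O-acetyl-8-allyl-5,6,7-trimethoxyflavanone F6.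
- Cross-metathesis with 2-methylbut-2-ene (second-generation Grubbs catalyst RuCl2(=CHPh)(H2IMes)(PCy3), CH2Cl2, 40 °C) should then give 12.

Step 5. The activated benzylic alcohol may undergo β-elimination to the cinnamate through its acidic α-hydrogens, inversion may be incomplete through partial ionisation, and coupling of the ortho-substituted phenol may be slow. The fallback takes the carboxyl carbon to the alcohol oxidation level before the etherification, so that no acidifying group flanks the reacting centre, and oxidises it back afterwards. It sets out from 8 and returns at 10.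
- Deallylation (Pd(PPh3)4, HCO2H, Et3N, THF) should give (3R)-3-(4-acetoxyphenyl)-3-hydroxypropanoic acid F7.
- Chemoselective reduction of the carboxylic acid (BH3·SMe2, THF, 0 °C) should give (1R)-1-(4-acetoxyphenyl)propane-1,3-diol F8.
- Silylation of the primary hydroxyl (TBSCl, imidazole, CH2Cl2, 0 °C) should give 4-[(1R)-3-(tert-butyldimethylsilyloxy)-1-hydroxypropyl]phenyl acetate F9.
- Mitsunobu coupling with 3 (PPh3, DIAD, toluene), again with inversion, should give 4-[(1S)-3-(tert-butyldimethylsilyloxy)-1-(3,4,5-trimethoxy-2-prenylphenoxy)propyl]phenyl acetate F10.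
- Desilylation (HF·pyridine, THF, 0 °C) should give 4-[(1S)-3-hydroxy-1-(3,4,5-trimethoxy-2-prenylphenoxy)propyl]phenyl acetate F11.
- Oxidation of the primary alcohol (TEMPO, PhI(OAc)2, MeCN/H2O) should then give 10.

Step 1. Alkylation may occur at oxygen in place of carbon, a second prenyl group may enter at the other ortho carbon, and attack may take place at the tertiary allylic terminus. The fallback fixes the site by a sigmatropic shift; it sets out from 1 and returns at 3.
- Palladium-catalysed O-alkylation with tert-butyl 2-methylbut-3-en-2-yl carbonate (Pd(PPh3)4, THF, 0 °C to rt) should give 1,2,3-trimethoxy-5-(2-methylbut-3-en-2-yloxy)benzene F12.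
- Aromatic Claisen rearrangement (xylene, 130 °C) moves the side chain to the ortho carbon with allylic transposition and should give 3.

**Further compounds**
F1 | step 7 | allyl 3,4,5-trimethoxyphenyl ether | C=CCOc1cc(OC)c(OC)c(OC)c1
F2 | step 7 | 2-allyl-3,4,5-trimethoxyphenol | COc1c(OC)cc(O)c(CC=C)c1OC
F3 | step 7 | allyl (3S)-3-(4-acetoxyphenyl)-3-(2-allyl-3,4,5-trimethoxyphenoxy)propanoate | COc1c(OC)cc(c(CC=C)c1OC)O[C@H](c1ccc(OC(C)=O)cc1)CC(=O)OCC=C
F4 | step 7 | (3S)-3-(4-acetoxyphenyl)-3-(2-allyl-3,4,5-trimethoxyphenoxy)propanoic acid | COc1c(OC)cc(c(CC=C)c1OC)O[C@H](c1ccc(OC(C)=O)cc1)CC(=O)O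
F5 | step 7 | (3S)-3-(4-acetoxyphenyl)-3-(2-allyl-3,4,5-trimethoxyphenoxy)propanoyl chloride | COc1c(OC)cc(c(CC=C)c1OC)O[C@H](c1ccc(OC(C)=O)cc1)CC(=O)Cl
F6 | step 7 | (2S)-4'-O-acetyl-8-allyl-5,6,7-trimethoxyflavanone | COc1c(OC)c2c(c(CC=C)c1OC)O[C@H](c1ccc(OC(C)=O)cc1)CC2=O
F7 | step 5 | (3R)-3-(4-acetoxyphenyl)-3-hydroxypropanoic acid | O[C@@H](c1ccc(OC(C)=O)cc1)CC(=O)O
F8 | step 5 | (1R)-1-(4-acetoxyphenyl)propane-1,3-diol | O[C@@H](c1ccc(OC(C)=O)cc1)CCO
F9 | step 5 | 4-[(1R)-3-(tert-butyldimethylsilyloxy)-1-hydroxypropyl]phenyl acetate | O[C@@H](c1ccc(OC(C)=O)cc1)CCO[Si](C)(C)C(C)(C)C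
F10 | step 5 | 4-[(1S)-3-(tert-butyldimethylsilyloxy)-1-(3,4,5-trimethoxy-2-prenylphenoxy)propyl]phenyl acetate | COc1c(OC)cc(c(CC=C(C)C)c1OC)O[C@H](c1ccc(OC(C)=O)cc1)CCO[Si](C)(C)C(C)(C)C
F11 | step 5 | 4-[(1S)-3-hydroxy-1-(3,4,5-trimethoxy-2-prenylphenoxy)propyl]phenyl acetate | COc1c(OC)cc(c(CC=C(C)C)c1OC)O[C@H](c1ccc(OC(C)=O)cc1)CCO
F12 | step 1 | 1,2,3-trimethoxy-5-(2-methylbut-3-en-2-yloxy)benzene | C=CC(C)(C)Oc1cc(OC)c(OC)c(OC)c1
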